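**Retrosynthetic overview**
1. The target is traced back to a 5',7'-dimethoxy-4'-isobutyl spirochroman: the two formyl groups come from a late double Rieche formylation, the free phenols from O-demethylation, and the isobutyl group from a methallyl group attached at C-4' by capture of the chroman-4'-yl cation (this sets C-4').
2. The spirochroman-4'-one behind it is opened in the pyran ring at O-1'–C-8a' (aryl–O) and C-2–C-3', giving camphenilone and the enolate of 1-(2-fluoro-4,6-dimethoxyphenyl)ethanone; the forward reaction is a one-pot aldol/SNAr annulation that sets the spiro centre.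
3. Enabling feature: the spiro carbon C-2 is the carbonyl carbon of camphenilone, flanked by a bridgehead CH and the quaternary CMe2 carbon, so it cannot enolise and is open to attack only on its exo face. Aryl carbon C-8a' (which carries the ring oxygen) is ortho to C-4a', which carries the C-4' acyl carbon, so a fluoride at C-8a' is activated for displacement by the C-2 alkoxide.
4. Ring order: the norbornane (from (−)-camphene by ozonolysis) and the benzene ring (1-fluoro-3,5-dimethoxybenzene) are bought in; the dihydropyran ring is the only ring built and is closed last, in step 3.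

Key step: step 3

Remark (assumption): (1S,4R)-(−)-camphene of high enantiomeric purity is used; every stereocentre of the target derives from it by substrate control, so its optical purity is carried through the route.

**Step 1**
Reactants: 1 (1S,4R)-(−)-camphene
Product: 3 (1R,4S)-camphenilone [(1R,4S)-3,3-dimethylbicyclo[2.2.1]heptan-2-one], via camphene ozonide 2 (not isolated)
Conditions: O3, CH2Cl2, −78 °C; then Me2S, −78 °C → rt
Reagents that add atoms: ozone, [O-][O+]=O
Why: Ozonolysis of the exocyclic 1,1-disubstituted alkene with reductive work-up removes the methylene carbon and leaves the ketone; no stereocentre is formed and both bridgehead centres are untouched (the one α to the new carbonyl cannot enolise).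

**Step 2**
Reactants: 4 1-fluoro-3,5-dimethoxybenzene
Product: 5 1-(2-fluoro-4,6-dimethoxyphenyl)ethan-1-one
Conditions: Ac2O, TfOH (10 mol %), CH2Cl2, 0 °C → rt
Reagents that add atoms: acetic anhydride, CC(=O)OC(C)=O
Why: Friedel–Crafts acylation of the activated arene should occur para to one methoxy group at the position flanked by F and OMe rather than between the two methoxy groups, as is usual for 5-substituted resorcinol dimethyl ethers; the minor 4-acyl isomer would be removed by chromatography.

**Step 3**
Reactants: 5 1-(2-fluoro-4,6-dimethoxyphenyl)ethan-1-one; 3 (1R,4S)-camphenilone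
Product: 8 (1R,2R,4S)-5',7'-dimethoxy-3,3-dimethylspiro[bicyclo[2.2.1]heptane-2,2'-chroman]-4'-one, via lithium enolate 6 (not isolated), via lithium aldolate 7 (not isolated)
Conditions: LiHMDS, THF, −78 °C; 3, −78 → −20 °C; then DMPU, 25 → 60 °C
Reagents that add atoms: none
Why: The lithium enolate 6 adds to the non-enolisable ketone 3 (aldol addition) and the tertiary alkoxide 7 then displaces the ortho fluoride by intramolecular SNAr through a Meisenheimer-type vinylogous enolate, a tandem aldol/SNAr chromanone annulation whose second stage is the fluoride counterpart of the oxa-Michael closure of the Kabbe chromanone synthesis. The pyranone ring closes in a 6-endo-trig addition–elimination mode, the attacked carbon C-8a' being the β-carbon of the aryl ketone. The only new stereocentre, the spiro carbon C-2, is set in the aldol stage by the norbornane framework: as in Grignard and hydride additions to camphenilone and fenchone, the nucleophile should enter on the exo face (syn to the one-carbon bridge), placing the CH2 group exo and the oxygen endo (2R); the SNAr stage does not touch it. The step needs exo facial selectivity at the carbonyl group and ring closure in preference to retro-aldol cleavage: the first is secured by the endo hydrogens of the C-5/C-6 bridge that screen the endo face, the second by the irreversible loss of fluoride, which drains the aldol equilibrium while ketone 3 has no enolisation pathway to be lost by. Should the aldol stage or a base-induced retro-oxa-Michael opening of 8 equilibrate the spiro centre, the same isomer is still expected, since it carries the larger CH2 substituent in the less hindered exo position.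

**Step 4**
Reactants: 8 (1R,2R,4S)-5',7'-dimethoxy-3,3-dimethylspiro[bicyclo[2.2.1]heptane-2,2'-chroman]-4'-one
Product: 9 (1R,2R,4S)-5',7'-dimethoxy-3,3-dimethylspiro[bicyclo[2.2.1]heptane-2,2'-chroman]-4'-ol (both C-4' epimers)
Conditions: LiAlH4, THF, 0 °C; aqueous NaOH work-up, used crude
Reagents that add atoms: none
Why: Hydride reduction of the aryl ketone gives the benzylic alcohol as a mixture of C-4' epimers, which is of no consequence because both ionise to the same cation in step 5.

**Step 5**
Reactants: 9 (1R,2R,4S)-5',7'-dimethoxy-3,3-dimethylspiro[bicyclo[2.2.1]heptane-2,2'-chroman]-4'-ol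
Product: 10 (1R,2R,4S,4'S)-5',7'-dimethoxy-3,3-dimethyl-4'-(2-methylprop-2-en-1-yl)spiro[bicyclo[2.2.1]heptane-2,2'-chromane]
Conditions: (2-methylallyl)SiMe3 (2 equiv), TMSOTf (10 mol %), CH2Cl2, −78 °C
Reagents that add atoms: (2-methylallyl)trimethylsilane, C=C(C)C[Si](C)(C)C
Why: Hosomi–Sakurai-type SN1 allylation in which the benzylic alcohol ionises to the 5',7'-dimethoxy-stabilised chroman-4'-yl cation, which the allylsilane should capture on the face anti to the pseudo-axial bridgehead C-1–H of the spiro-norbornane (the bulkier CMe2 carbon lies pseudo-equatorial), so that the new C–C bond ends trans to C-1 and C-4' is S.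

**Step 6**
Reactants: 10 (1R,2R,4S,4'S)-5',7'-dimethoxy-3,3-dimethyl-4'-(2-methylprop-2-en-1-yl)spiro[bicyclo[2.2.1]heptane-2,2'-chromane]
Product: 11 (1R,2R,4S,4'S)-5',7'-dimethoxy-3,3-dimethyl-4'-(2-methylpropyl)spiro[bicyclo[2.2.1]heptane-2,2'-chromane]
Conditions: H2 (1 atm), PtO2, EtOAc, rt
Reagents that add atoms: none
Why: Catalytic hydrogenation of the 1,1-disubstituted alkene gives the isobutyl group without a new stereocentre; platinum is chosen over palladium to minimise double-bond migration towards C-4', which would erase that centre.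

**Step 7**
Reactants: 11 (1R,2R,4S,4'S)-5',7'-dimethoxy-3,3-dimethyl-4'-(2-methylpropyl)spiro[bicyclo[2.2.1]heptane-2,2'-chromane]
Product: 12 (1R,2R,4S,4'S)-5',7'-dimethoxy-3,3-dimethyl-4'-(2-methylpropyl)spiro[bicyclo[2.2.1]heptane-2,2'-chromane]-6',8'-dicarbaldehyde
Conditions: Cl2CHOMe (5 equiv), TiCl4 (5 equiv), CH2Cl2, −20 → 0 °C; then ice-water
Reagents that add atoms: dichloromethyl methyl ether, COC(Cl)Cl; water, O
Why: Rieche formylation, in which C-6' and C-8' are the only free ring positions and each is ortho/para to three oxygen substituents, so double electrophilic substitution and hydrolysis of the α-chloro ethers should give the dialdehyde without a regiochemical issue.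

**Step 8**
Reactants: 12 (1R,2R,4S,4'S)-5',7'-dimethoxy-3,3-dimethyl-4'-(2-methylpropyl)spiro[bicyclo[2.2.1]heptane-2,2'-chromane]-6',8'-dicarbaldehyde
Product: 13 (1R,2R,4S,4'S)-5',7'-dihydroxy-3,3-dimethyl-4'-(2-methylpropyl)spiro[bicyclo[2.2.1]heptane-2,2'-chromane]-6',8'-dicarbaldehyde (target)
Conditions: NaSEt (6 equiv), DMF, 100 °C; then 1 M HCl
Reagents that add atoms: none
Why: SN2 O-demethylation by thiolate, in which each methoxy group is ortho or para to both formyl groups and so behaves as a vinylogous methyl ester cleaved at the methyl carbon, while the tertiary spiro ether, the aldehydes and C-4' (its C–H is meta to both formyl groups and not acidified) should survive these non-acidic conditions.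

**Compound list**
1 | (1S,4R)-(−)-camphene [(1S,4R)-2,2-dimethyl-3-methylidenebicyclo[2.2.1]heptane] | C=C1[C@@H]2CC[C@@H](C2)C1(C)C | starting material
2 | camphene secondary ozonide (spiro-1,2,4-trioxolane, epimers at the trioxolane carbon) | C1OOC2(O1)[C@@H]1CC[C@@H](C1)C2(C)C | intermediate (not isolated)
3 | (1R,4S)-camphenilone [(1R,4S)-3,3-dimethylbicyclo[2.2.1]heptan-2-one] | O=C1[C@@H]2CC[C@@H](C2)C1(C)C | intermediate
4 | 1-fluoro-3,5-dimethoxybenzene | COc1cc(F)cc(OC)c1 | starting material
5 | 1-(2-fluoro-4,6-dimethoxyphenyl)ethan-1-one | CC(=O)c1c(F)cc(OC)cc1OC | intermediate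
6 | lithium enolate of 5 | [Li+].[O-]C(=C)c1c(F)cc(OC)cc1OC | intermediate (not isolated)
7 | lithium aldolate, lithium (1R,2R,4S)-2-[2-(2-fluoro-4,6-dimethoxyphenyl)-2-oxoethyl]-3,3-dimethylbicyclo[2.2.1]heptan-2-olate | [Li+].[O-][C@]1(CC(=O)c2c(F)cc(OC)cc2OC)[C@@H]2CC[C@@H](C2)C1(C)C | intermediate (not isolated)
8 | (1R,2R,4S)-5',7'-dimethoxy-3,3-dimethylspiro[bicyclo[2.2.1]heptane-2,2'-chroman]-4'-one | O=C1C[C@@]2(Oc3cc(OC)cc(OC)c31)[C@@H]1CC[C@@H](C1)C2(C)C | intermediate
9 | (1R,2R,4S)-5',7'-dimethoxy-3,3-dimethylspiro[bicyclo[2.2.1]heptane-2,2'-chroman]-4'-ol (C-4' epimers) | OC1C[C@@]2(Oc3cc(OC)cc(OC)c31)[C@@H]1CC[C@@H](C1)C2(C)C | intermediate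
10 | (1R,2R,4S,4'S)-5',7'-dimethoxy-3,3-dimethyl-4'-(2-methylprop-2-en-1-yl)spiro[bicyclo[2.2.1]heptane-2,2'-chromane] | C=C(C)C[C@H]1C[C@@]2(Oc3cc(OC)cc(OC)c31)[C@@H]1CC[C@@H](C1)C2(C)C | intermediate
11 | (1R,2R,4S,4'S)-5',7'-dimethoxy-3,3-dimethyl-4'-(2-methylpropyl)spiro[bicyclo[2.2.1]heptane-2,2'-chromane] | CC(C)C[C@H]1C[C@@]2(Oc3cc(OC)cc(OC)c31)[C@@H]1CC[C@@H](C1)C2(C)C | intermediate
12 | (1R,2R,4S,4'S)-5',7'-dimethoxy-3,3-dimethyl-4'-(2-methylpropyl)spiro[bicyclo[2.2.1]heptane-2,2'-chromane]-6',8'-dicarbaldehyde | CC(C)C[C@H]1C[C@@]2(Oc3c(C=O)c(OC)c(C=O)c(OC)c31)[C@@H]1CC[C@@H](C1)C2(C)C | intermediate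
13 | (1R,2R,4S,4'S)-5',7'-dihydroxy-3,3-dimethyl-4'-(2-methylpropyl)spiro[bicyclo[2.2.1]heptane-2,2'-chromane]-6',8'-dicarbaldehyde | CC(C)C[C@H]1C[C@@]2(Oc3c(C=O)c(O)c(C=O)c(O)c31)[C@@H]1CC[C@@H](C1)C2(C)C | target

**Step count and risks**
Total step count: 8. Longest linear sequence: 7 steps (steps 2–8 from 4; the camphene branch, steps 1 and 3–8, is equally long).

The three steps most likely to fail:

Step 3. Retro-aldol cleavage of the crowded aldolate 7 may outrun fluoride displacement on the electron-rich ring, since the two methoxy groups weaken the activation by the ketone; the enolate would then be lost to self-condensation, and base-induced ring opening of 8 could erode the spiro configuration. The fallback sets out from 3 and closes the ring through the O–C-2 bond instead of the aryl–O bond. The dianion of commercial 2'-hydroxy-4',6'-dimethoxyacetophenone (2.2 equiv LDA, THF, −78 °C) is added to 3 to give the aldol 1-(2-hydroxy-4,6-dimethoxyphenyl)-2-[(1R,2R,4S)-2-hydroxy-3,3-dimethylbicyclo[2.2.1]heptan-2-yl]ethan-1-one F1. Pyrrolidine in hot ethanol should dehydrate it to the enone (E)-2-[(1R,4S)-3,3-dimethylbicyclo[2.2.1]heptan-2-ylidene]-1-(2-hydroxy-4,6-dimethoxyphenyl)ethan-1-one F2, whose phenol closes the ring by oxa-Michael addition (Kabbe-type closure) under equilibrating conditions, which should favour the isomer with the CH2 group exo. The fallback comes back to the route at chromanone 8.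

Step 5. The silane may attack the planar benzylic cation on the wrong face (syn to C-1, along the chair-like axial trajectory), which would give mainly the 4'-epimer, or the cation may lose a proton to the 2H-chromene and oligomerise. The fallback sets out from 8 and reverses the order in which carbon and hydrogen reach C-4'. Isobutylmagnesium bromide with CeCl3 (THF, −78 → 0 °C; the cerium reagent suppresses enolisation) adds to the ketone to give (1R,2R,4S)-5',7'-dimethoxy-3,3-dimethyl-4'-(2-methylpropyl)spiro[bicyclo[2.2.1]heptane-2,2'-chroman]-4'-ol F3. Ionic hydrogenation (Et3SiH, CF3CO2H, CH2Cl2, −40 °C) then delivers hydride last to the tertiary benzylic cation. Because the entering group is now H and not the side chain, a facial preference opposite to the one assumed in step 5 leads to the same (4'S) isomer. The fallback comes back to the route at 11, and step 6 is then not needed.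

Step 8. Cleavage of the second methyl ether may stall once the ring has become a phenoxide, and the hot thiolate may attack the electron-poor dialdehyde ring (addition to a formyl group or displacement of methoxide) instead of the methyl carbon. The fallback sets out from 11 and changes the order of events. Both methyl ethers are removed before any aldehyde is present (NaSEt, DMF, 140 °C) to give (1R,2R,4S,4'S)-3,3-dimethyl-4'-(2-methylpropyl)spiro[bicyclo[2.2.1]heptane-2,2'-chromane]-5',7'-diol F4. A double Vilsmeier–Haack formylation of the free diol (POCl3, DMF, MeCN, 0 °C → rt; then aqueous NaOAc), the way diformylphloroglucinol itself is made, should then give the target. The fallback comes back to the route at 13 and also avoids TiCl4.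

**Further compounds**
F1 | step 3 | 1-(2-hydroxy-4,6-dimethoxyphenyl)-2-[(1R,2R,4S)-2-hydroxy-3,3-dimethylbicyclo[2.2.1]heptan-2-yl]ethan-1-one | COc1cc(O)c(C(=O)C[C@@]2(O)[C@@H]3CC[C@@H](C3)C2(C)C)c(OC)c1
F2 | step 3 | (E)-2-[(1R,4S)-3,3-dimethylbicyclo[2.2.1]heptan-2-ylidene]-1-(2-hydroxy-4,6-dimethoxyphenyl)ethan-1-one | COc1cc(O)c(C(=O)/C=C2\[C@@H]3CC[C@@H](C3)C2(C)C)c(OC)c1
F3 | step 5 | (1R,2R,4S)-5',7'-dimethoxy-3,3-dimethyl-4'-(2-methylpropyl)spiro[bicyclo[2.2.1]heptane-2,2'-chroman]-4'-ol (C-4' epimers) | CC(C)CC1(O)C[C@@]2(Oc3cc(OC)cc(OC)c31)[C@@H]1CC[C@@H](C1)C2(C)C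
F4 | step 8 | (1R,2R,4S,4'S)-3,3-dimethyl-4'-(2-methylpropyl)spiro[bicyclo[2.2.1]heptane-2,2'-chromane]-5',7'-diol | CC(C)C[C@H]1C[C@@]2(Oc3cc(O)cc(O)c31)[C@@H]1CC[C@@H](C1)C2(C)C
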